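**Retrosynthetic overview**

1. Numbering used: ring B = C1 (carbinol with methyl), C2 (CHBr), C3, C4 (CH carrying the chain), C5, C6; chain = C2′(OH)(Me)–C3′=C4′; ring A = the bromo-dimethyl-methylidenecyclohexane on C4′.
2. Last disconnections: the two Si–O bonds, then the E-alkene C3′=C4′ (Julia–Kocienski olefination of a ring-A tetrazolyl sulfone with a ring-B α-silyloxy aldehyde).
3. Ring B: cis-bromohydrin C1/C2 ⇒ equatorial methyl addition to a 2-bromoketone ⇒ β-keto ester (tert-butyl ester on C2 as regiochemical marker, removed by bromination–decarboxylation) ⇒ bonds C1–C2 and C4–C5 made in one annulation of an acyclic epoxy ester with a three-carbon sulfonyl N-methoxy-N-methylamide.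
4. Feature that allows this: the tertiary carbinol C2′ is exocyclic and vicinal to the ring methine C4 (the O–C2′–C4–H unit is the retron of a trisubstituted epoxide opened with inversion at its CH carbon), and C1 is at ketone level next to the enolisable C2. One Sharpless epoxide therefore sets C2′ and C4; the sulfone on C5 and the ester on C2 are removed later.
5. Ring A is built separately (bromonium cyclisation of a prenylated acetoacetate, methylenation, reduction, lipase resolution); ring B (step 6) and ring A (step 13) are formed independently and joined in step 19.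

Key step: step 6

Assumption: in step 16 screening finds a lipase that acylates the (1S,3R)-alcohol faster; if it finds only the opposite preference, the acetate is the wanted enantiomer and is carried on after methanolysis (K2CO3, MeOH).

**Route**

Step 1
Reactants: 1 tert-butyl acetate; 2 1-bromo-3-methylbut-2-ene
Product: 3 tert-butyl 5-methylhex-4-enoate
Conditions: LiN(iPr)2 (LDA), THF, −78 °C; then 2, −78 → 0 °C
Reagents that add atoms: none
Why: Alkylation of the lithium ester enolate with the primary allylic bromide (SN2) should give the prenylated ester, with no stereocentre formed.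

Step 2
Reactants: 3 tert-butyl 5-methylhex-4-enoate
Product: 4 tert-butyl (4E)-6-hydroxy-5-methylhex-4-enoate
Conditions: SeO2 (cat.), t-BuOOH, CH2Cl2, rt
Reagents that add atoms: tert-butyl hydroperoxide, CC(C)(C)OO
Why: SeO2-catalysed allylic oxidation (ene reaction, then [2,3]-shift) should hydroxylate the E-methyl group of the trisubstituted alkene, which fixes the E geometry that the epoxide needs.

Step 3
Reactants: 4 tert-butyl (4E)-6-hydroxy-5-methylhex-4-enoate
Product: 5 tert-butyl 3-[(2R,3R)-3-(hydroxymethyl)-3-methyloxiran-2-yl]propanoate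
Conditions: Ti(OiPr)4, D-(−)-diethyl tartrate, t-BuOOH, 4 Å molecular sieves, CH2Cl2, −20 °C
Reagents that add atoms: tert-butyl hydroperoxide, CC(C)(C)OO
Why: Sharpless asymmetric epoxidation with the D-tartrate should deliver oxygen to one face of the E-allylic alcohol and set both epoxide carbons as (2R,3R), the future carbinol C2′ and, after inversion, ring-B C4.

Step 4
Reactants: 5 tert-butyl 3-[(2R,3R)-3-(hydroxymethyl)-3-methyloxiran-2-yl]propanoate
Product: 6 tert-butyl 3-[(2R,3R)-3-({[tert-butyl(dimethyl)silyl]oxy}methyl)-3-methyloxiran-2-yl]propanoate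
Conditions: TBSCl, imidazole, DMF, rt
Reagents that add atoms: tert-butyldimethylsilyl chloride, CC(C)(C)[Si](C)(C)Cl
Why: Silyl ether formation on the primary alcohol prevents alkoxide formation and Payne rearrangement under the strong base of step 6.

Step 5
Reactants: 7 3-(benzenesulfonyl)propanoic acid
Product: 8 3-(benzenesulfonyl)-N-methoxy-N-methylpropanamide
Conditions: CDI, CH2Cl2, rt; then MeNH(OMe)·HCl
Reagents that add atoms: N,O-dimethylhydroxylamine hydrochloride, CNOC.Cl
Why: Amide coupling through the acyl imidazole gives an acyl donor that stops at the ketone stage and carries the sulfone as a temporary activating group for C5.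

Step 6
Reactants: 6 tert-butyl 3-[(2R,3R)-3-({[tert-butyl(dimethyl)silyl]oxy}methyl)-3-methyloxiran-2-yl]propanoate; 8 3-(benzenesulfonyl)-N-methoxy-N-methylpropanamide
Product: 11 tert-butyl (5R)-5-[(2S)-1-{[tert-butyl(dimethyl)silyl]oxy}-2-hydroxypropan-2-yl]-2-oxocyclohex-3-ene-1-carboxylate, via acyclic epoxy keto sulfone 9 (not isolated), via cyclised sulfonyl ketone 10 (not isolated)
Conditions: LiN(iPr)2 (2.3 equiv), THF, −78 → 0 °C; AcOH; then DBU, CH2Cl2, 0 °C
Reagents that add atoms: none
Why: After double lithiation (ester α-carbon of 6, α-sulfonyl carbon of 8) the ester enolate acylates the N-methoxy-N-methylamide (crossed Claisen condensation, ring-B bond C1–C2) and the α-sulfonyl carbanion opens the epoxide by SN2 at its CH carbon (ring-B bond C4–C5), and whichever bond forms first the second event is intramolecular and leads to the same ring 10, from which DBU expels sulfinate by E1cB elimination. The closest known reaction types are the synthesis of β-keto esters from ester enolates and N-methoxy-N-methylamides and the cyclisation of epoxy sulfone carbanions. Ring B closes in the 6-exo-tet mode at the epoxide (6-exo-trig acyl substitution if the epoxide is opened first), the 7-endo alternative being SN2 at a fully substituted carbon. Ring carbon C4 is set by inversion at the epoxide CH and C2′ keeps its C–O bond, so both follow from the Sharpless epoxide, while the ester-bearing C2 is enolisable and needs no control. The step needs C-acylation and carbanion alkylation to outrun 3-exo attack of the ester enolate on the epoxide, O-alkylation and lactonisation by the freed tertiary alkoxide, which the low temperature, the higher nucleophilicity of the sulfonyl carbanion and the unreactive tert-butyl ester should secure. Under DBU the β-keto ester is the acidic site, which shields the γ-stereocentre C4 of the enone from epimerisation.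

Step 7
Reactants: 11 tert-butyl (5R)-5-[(2S)-1-{[tert-butyl(dimethyl)silyl]oxy}-2-hydroxypropan-2-yl]-2-oxocyclohex-3-ene-1-carboxylate
Product: 12 tert-butyl (5S)-5-[(2S)-1-{[tert-butyl(dimethyl)silyl]oxy}-2-hydroxypropan-2-yl]-2-oxocyclohexane-1-carboxylate
Conditions: H2 (1 atm), Pd/C, EtOAc, rt
Reagents that add atoms: none
Why: Heterogeneous hydrogenation of the disubstituted enone C=C removes the unsaturation left by the sulfone without touching ketone, ester or silyl ether, and no stereocentre changes.

Step 8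
Reactants: 12 tert-butyl (5S)-5-[(2S)-1-{[tert-butyl(dimethyl)silyl]oxy}-2-hydroxypropan-2-yl]-2-oxocyclohexane-1-carboxylate
Product: 14 (2S,4S)-2-bromo-4-[(2S)-1,2-dihydroxypropan-2-yl]cyclohexan-1-one, via bromo keto ester 13 (not isolated)
Conditions: NBS, Et3N (cat.), CH2Cl2, 0 °C; then TFA, H2O, CH2Cl2, 0 °C → rt
Reagents that add atoms: N-bromosuccinimide, O=C1CCC(=O)N1Br
Why: Bromination at the doubly activated carbon followed by acid cleavage of the tert-butyl ester and decarboxylation (halogenation–dealkoxycarbonylation of a β-keto ester) should give the 2-bromoketone regiospecifically, ketonisation of the bromo-enol by axial protonation should place bromine equatorial and cis to the C4 chain (2S), and the acid also removes the primary silyl group.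

Step 9
Reactants: 14 (2S,4S)-2-bromo-4-[(2S)-1,2-dihydroxypropan-2-yl]cyclohexan-1-one
Product: 15 (1R,2S,4S)-2-bromo-4-[(2S)-1,2-dihydroxypropan-2-yl]-1-methylcyclohexan-1-ol
Conditions: MeTi(OiPr)3 (excess), THF, −30 °C → rt
Reagents that add atoms: methyltitanium triisopropoxide, C[Ti](OC(C)C)(OC(C)C)OC(C)C
Why: 1,2-Addition of the non-basic methyltitanium reagent should occur from the equatorial direction (its usual preference on cyclohexanones, reinforced by attack anti to the C–Br bond as in the polar Felkin–Anh model), giving the axial tertiary alcohol (1R) cis to bromine without enolising the bromoketone, while the side-chain titanium diolate on the equatorial C4 substituent is too far from the carbonyl for intramolecular delivery.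

Step 10
Reactants: 15 (1R,2S,4S)-2-bromo-4-[(2S)-1,2-dihydroxypropan-2-yl]-1-methylcyclohexan-1-ol
Product: 16 (2S)-2-[(1S,3S,4R)-3-bromo-4-methyl-4-(triethylsilyloxy)cyclohexyl]-1,2-bis(triethylsilyloxy)propane
Conditions: TESOTf, 2,6-lutidine, CH2Cl2, −78 → 0 °C
Reagents that add atoms: triethylsilyl trifluoromethanesulfonate, CC[Si](CC)(CC)OS(=O)(=O)C(F)(F)F
Why: Silylation with the silyl triflate protects the two tertiary hydroxyl groups for the basic olefination and turns the primary one into the precursor of the aldehyde.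

Step 11
Reactants: 16 (2S)-2-[(1S,3S,4R)-3-bromo-4-methyl-4-(triethylsilyloxy)cyclohexyl]-1,2-bis(triethylsilyloxy)propane
Product: 17 (2S)-2-[(1S,3S,4R)-3-bromo-4-methyl-4-(triethylsilyloxy)cyclohexyl]-2-(triethylsilyloxy)propanal
Conditions: (COCl)2, DMSO, CH2Cl2, −78 → −30 °C; then Et3N
Reagents that add atoms: none
Why: Swern oxidation converts a primary triethylsilyl ether directly into the aldehyde while the hindered tertiary silyl ethers stay intact, and the α-carbon carries no hydrogen so C2′ cannot epimerise.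

Step 12
Reactants: 18 methyl 3-oxobutanoate; 2 1-bromo-3-methylbut-2-ene
Product: 19 methyl 7-methyl-3-oxooct-6-enoate
Conditions: NaH, THF, 0 °C; n-BuLi, 0 °C; then 2
Reagents that add atoms: none
Why: γ-Alkylation of the acetoacetate dianion with the allylic bromide gives the cyclisation substrate.

Step 13
Reactants: 19 methyl 7-methyl-3-oxooct-6-enoate
Product: 20 methyl (1RS,3RS)-3-bromo-2,2-dimethyl-6-oxocyclohexane-1-carboxylate
Conditions: BDSB (Et2SBr·SbCl5Br), MeNO2, −25 °C
Reagents that add atoms: bromodiethylsulfonium bromopentachloroantimonate, CC[S+](Br)CC.Cl[Sb-](Cl)(Cl)(Cl)(Cl)Br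
Why: Bromonium-induced cation–olefin cyclisation through a chair transition state, terminated by C-alkylation of the β-keto ester enol, should place bromine equatorial, and the enolisable C1 ester settles equatorial, so that bromine and ester are cis in the racemate.

Step 14
Reactants: 20 methyl (1RS,3RS)-3-bromo-2,2-dimethyl-6-oxocyclohexane-1-carboxylate
Product: 21 methyl (1RS,3SR)-3-bromo-2,2-dimethyl-6-methylidenecyclohexane-1-carboxylate
Conditions: Ph3PCH3Br, KOtBu, toluene, 0 °C → rt
Reagents that add atoms: methyltriphenylphosphonium bromide, C[P+](c1ccccc1)(c1ccccc1)c1ccccc1.[Br-]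
Why: Wittig methylenation of the hindered, poorly enolised ketone installs the exocyclic methylidene group, and C1 stays in its equatorial (thermodynamic) configuration.

Step 15
Reactants: 21 methyl (1RS,3SR)-3-bromo-2,2-dimethyl-6-methylidenecyclohexane-1-carboxylate
Product: 22 [(1RS,3SR)-3-bromo-2,2-dimethyl-6-methylidenecyclohexyl]methanol
Conditions: iBu2AlH (DIBAL-H), CH2Cl2, −78 °C
Reagents that add atoms: none
Why: Hydride reduction of the ester gives the primary alcohol and removes the acidic α-hydrogen, so the C1 configuration is fixed.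

Step 16
Reactants: 22 [(1RS,3SR)-3-bromo-2,2-dimethyl-6-methylidenecyclohexyl]methanol
Product: 23 [(1R,3S)-3-bromo-2,2-dimethyl-6-methylidenecyclohexyl]methanol
Conditions: lipase (immobilised; the enzyme is chosen by screening to leave the (1R,3S)-alcohol), vinyl acetate, t-BuOMe, 30 °C, stopped past half conversion
Reagents that add atoms: none
Why: Lipase-catalysed enantioselective transesterification (kinetic resolution) should acylate the (1S,3R)-enantiomer faster and leave the (1R,3S)-alcohol, which is separated from the acetate by chromatography.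

Step 17
Reactants: 23 [(1R,3S)-3-bromo-2,2-dimethyl-6-methylidenecyclohexyl]methanol
Product: 24 5-({[(1R,3S)-3-bromo-2,2-dimethyl-6-methylidenecyclohexyl]methyl}sulfanyl)-1-phenyl-1H-tetrazole
Conditions: 1-phenyl-1H-tetrazole-5-thiol, PPh3, DIAD, THF, 0 °C → rt
Reagents that add atoms: 1-phenyl-1H-tetrazole-5-thiol, Sc1nnnn1-c1ccccc1
Why: Mitsunobu thioetherification of the primary alcohol installs the tetrazolyl sulfide without touching the stereocentres.

Step 18
Reactants: 24 5-({[(1R,3S)-3-bromo-2,2-dimethyl-6-methylidenecyclohexyl]methyl}sulfanyl)-1-phenyl-1H-tetrazole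
Product: 25 5-({[(1R,3S)-3-bromo-2,2-dimethyl-6-methylidenecyclohexyl]methyl}sulfonyl)-1-phenyl-1H-tetrazole
Conditions: H2O2 (30% aq.), (NH4)6Mo7O24·4H2O (cat.), EtOH, 0 °C → rt
Reagents that add atoms: hydrogen peroxide, OO
Why: Molybdate-catalysed peroxide oxidation converts the sulfide into the sulfone faster than it epoxidises the unactivated exocyclic alkene.

Step 19
Reactants: 17 (2S)-2-[(1S,3S,4R)-3-bromo-4-methyl-4-(triethylsilyloxy)cyclohexyl]-2-(triethylsilyloxy)propanal; 25 5-({[(1R,3S)-3-bromo-2,2-dimethyl-6-methylidenecyclohexyl]methyl}sulfonyl)-1-phenyl-1H-tetrazole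
Product: 26 {[(1R,2S,4S)-2-bromo-4-[(2S,3E)-4-[(1R,3S)-3-bromo-2,2-dimethyl-6-methylidenecyclohexyl]-2-(triethylsilyloxy)but-3-en-2-yl]-1-methylcyclohexyl]oxy}triethylsilane
Conditions: 25, KN(SiMe3)2, DME, −60 °C; then 17, −60 °C → rt
Reagents that add atoms: none
Why: Julia–Kocienski olefination (addition, Smiles rearrangement, loss of SO2 and tetrazolate) should give the E-alkene C3′=C4′, as expected for a 1-phenyltetrazolyl sulfone and a hindered aldehyde with a potassium counter-ion.

Step 20
Reactants: 26 {[(1R,2S,4S)-2-bromo-4-[(2S,3E)-4-[(1R,3S)-3-bromo-2,2-dimethyl-6-methylidenecyclohexyl]-2-(triethylsilyloxy)but-3-en-2-yl]-1-methylcyclohexyl]oxy}triethylsilane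
Product: 27 (1R,2S,4S)-2-bromo-4-[(2S,3E)-4-[(1R,3S)-3-bromo-2,2-dimethyl-6-methylidenecyclohexyl]-2-hydroxybut-3-en-2-yl]-1-methylcyclohexan-1-ol
Conditions: HF·pyridine, pyridine, THF, 0 °C → rt
Reagents that add atoms: none
Why: Buffered fluoride cleavage of the two tertiary silyl ethers releases the diol, and because both bromides are equatorial and have neither an anti-periplanar hydrogen nor an anti alkoxide, elimination and epoxide formation are not expected.

**Compound list**

1 | tert-butyl acetate | CC(=O)OC(C)(C)C | starting material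
2 | 1-bromo-3-methylbut-2-ene | CC(C)=CCBr | starting material
3 | tert-butyl 5-methylhex-4-enoate | CC(C)=CCCC(=O)OC(C)(C)C | intermediate
4 | tert-butyl (4E)-6-hydroxy-5-methylhex-4-enoate | OC/C(C)=C/CCC(=O)OC(C)(C)C | intermediate
5 | tert-butyl 3-[(2R,3R)-3-(hydroxymethyl)-3-methyloxiran-2-yl]propanoate | CC(C)(C)OC(=O)CC[C@H]1O[C@]1(C)CO | intermediate
6 | tert-butyl 3-[(2R,3R)-3-({[tert-butyl(dimethyl)silyl]oxy}methyl)-3-methyloxiran-2-yl]propanoate | CC(C)(C)OC(=O)CC[C@H]1O[C@]1(C)CO[Si](C)(C)C(C)(C)C | intermediate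
7 | 3-(benzenesulfonyl)propanoic acid | OC(=O)CCS(=O)(=O)c1ccccc1 | starting material
8 | 3-(benzenesulfonyl)-N-methoxy-N-methylpropanamide | CON(C)C(=O)CCS(=O)(=O)c1ccccc1 | intermediate
9 | tert-butyl 5-(benzenesulfonyl)-2-{[(2R,3R)-3-({[tert-butyl(dimethyl)silyl]oxy}methyl)-3-methyloxiran-2-yl]methyl}-3-oxopentanoate (present as its lithiated form; C2 unassigned) | CC(C)(C)OC(=O)C(C[C@H]1O[C@]1(C)CO[Si](C)(C)C(C)(C)C)C(=O)CCS(=O)(=O)c1ccccc1 | intermediate (not isolated)
10 | tert-butyl 4-(benzenesulfonyl)-5-[(2S)-1-{[tert-butyl(dimethyl)silyl]oxy}-2-hydroxypropan-2-yl]-2-oxocyclohexane-1-carboxylate (ring C5 configured as in 11; C1 and C4 unassigned) | CC(C)(C)[Si](C)(C)OC[C@@](C)(O)[C@H]1C(S(=O)(=O)c2ccccc2)CC(=O)C(C(=O)OC(C)(C)C)C1 | intermediate (not isolated)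
11 | tert-butyl (5R)-5-[(2S)-1-{[tert-butyl(dimethyl)silyl]oxy}-2-hydroxypropan-2-yl]-2-oxocyclohex-3-ene-1-carboxylate (C1 enolisable) | CC(C)(C)[Si](C)(C)OC[C@@](C)(O)[C@H]1C=CC(=O)C(C(=O)OC(C)(C)C)C1 | intermediate
12 | tert-butyl (5S)-5-[(2S)-1-{[tert-butyl(dimethyl)silyl]oxy}-2-hydroxypropan-2-yl]-2-oxocyclohexane-1-carboxylate (C1 enolisable) | CC(C)(C)[Si](C)(C)OC[C@@](C)(O)[C@H]1CCC(=O)C(C(=O)OC(C)(C)C)C1 | intermediate
13 | tert-butyl (5S)-1-bromo-5-[(2S)-1-{[tert-butyl(dimethyl)silyl]oxy}-2-hydroxypropan-2-yl]-2-oxocyclohexane-1-carboxylate (C1 unassigned) | CC(C)(C)[Si](C)(C)OC[C@@](C)(O)[C@H]1CCC(=O)C(Br)(C(=O)OC(C)(C)C)C1 | intermediate (not isolated)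
14 | (2S,4S)-2-bromo-4-[(2S)-1,2-dihydroxypropan-2-yl]cyclohexan-1-one | OC[C@@](C)(O)[C@H]1CCC(=O)[C@@H](Br)C1 | intermediate
15 | (1R,2S,4S)-2-bromo-4-[(2S)-1,2-dihydroxypropan-2-yl]-1-methylcyclohexan-1-ol | OC[C@@](C)(O)[C@H]1CC[C@@](C)(O)[C@@H](Br)C1 | intermediate
16 | (2S)-2-[(1S,3S,4R)-3-bromo-4-methyl-4-(triethylsilyloxy)cyclohexyl]-1,2-bis(triethylsilyloxy)propane | CC[Si](CC)(CC)OC[C@@](C)(O[Si](CC)(CC)CC)[C@H]1CC[C@@](C)(O[Si](CC)(CC)CC)[C@@H](Br)C1 | intermediate
17 | (2S)-2-[(1S,3S,4R)-3-bromo-4-methyl-4-(triethylsilyloxy)cyclohexyl]-2-(triethylsilyloxy)propanal | O=C[C@@](C)(O[Si](CC)(CC)CC)[C@H]1CC[C@@](C)(O[Si](CC)(CC)CC)[C@@H](Br)C1 | intermediate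
18 | methyl 3-oxobutanoate | COC(=O)CC(C)=O | starting material
19 | methyl 7-methyl-3-oxooct-6-enoate | COC(=O)CC(=O)CCC=C(C)C | intermediate
20 | methyl (1RS,3RS)-3-bromo-2,2-dimethyl-6-oxocyclohexane-1-carboxylate (racemate, both enantiomers shown) | O=C1CC[C@H](Br)C(C)(C)[C@@H]1C(=O)OC.O=C1CC[C@@H](Br)C(C)(C)[C@H]1C(=O)OC | intermediate
21 | methyl (1RS,3SR)-3-bromo-2,2-dimethyl-6-methylidenecyclohexane-1-carboxylate (racemate, both enantiomers shown) | C=C1CC[C@H](Br)C(C)(C)[C@@H]1C(=O)OC.C=C1CC[C@@H](Br)C(C)(C)[C@H]1C(=O)OC | intermediate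
22 | [(1RS,3SR)-3-bromo-2,2-dimethyl-6-methylidenecyclohexyl]methanol (racemate, both enantiomers shown) | C=C1CC[C@H](Br)C(C)(C)[C@@H]1CO.C=C1CC[C@@H](Br)C(C)(C)[C@H]1CO | intermediate
23 | [(1R,3S)-3-bromo-2,2-dimethyl-6-methylidenecyclohexyl]methanol | C=C1CC[C@H](Br)C(C)(C)[C@@H]1CO | intermediate
24 | 5-({[(1R,3S)-3-bromo-2,2-dimethyl-6-methylidenecyclohexyl]methyl}sulfanyl)-1-phenyl-1H-tetrazole | C=C1CC[C@H](Br)C(C)(C)[C@@H]1CSc1nnnn1-c1ccccc1 | intermediate
25 | 5-({[(1R,3S)-3-bromo-2,2-dimethyl-6-methylidenecyclohexyl]methyl}sulfonyl)-1-phenyl-1H-tetrazole | C=C1CC[C@H](Br)C(C)(C)[C@@H]1CS(=O)(=O)c1nnnn1-c1ccccc1 | intermediate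
26 | {[(1R,2S,4S)-2-bromo-4-[(2S,3E)-4-[(1R,3S)-3-bromo-2,2-dimethyl-6-methylidenecyclohexyl]-2-(triethylsilyloxy)but-3-en-2-yl]-1-methylcyclohexyl]oxy}triethylsilane | C=C1CC[C@H](Br)C(C)(C)[C@@H]1/C=C/[C@@](C)(O[Si](CC)(CC)CC)[C@H]1CC[C@@](C)(O[Si](CC)(CC)CC)[C@@H](Br)C1 | intermediate
27 | (1R,2S,4S)-2-bromo-4-[(2S,3E)-4-[(1R,3S)-3-bromo-2,2-dimethyl-6-methylidenecyclohexyl]-2-hydroxybut-3-en-2-yl]-1-methylcyclohexan-1-ol | C=C1CC[C@H](Br)C(C)(C)[C@@H]1/C=C/[C@@](C)(O)[C@H]1CC[C@@](C)(O)[C@@H](Br)C1 | target

**Step count and risks**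

Total step count: 20. Longest linear sequence: 12 steps (steps 1–4, 6–11, 19, 20, from tert-butyl acetate).

Steps most likely to fail:

Step 6 (annulation). Proton transfer between the two lithiated partners, 3-exo attack of the ester enolate on the epoxide, or O-alkylation of the keto-ester enolate may outrun the intended C-acylation and 6-exo alkylation. The fallback sets out from 6 and returns at 12; it makes the two bonds in separate operations through a temporary lactone ring. Epoxide 6 would be opened at its CH carbon with [2-(1,3-dioxolan-2-yl)ethyl]magnesium bromide and catalytic CuI (THF, −30 °C; copper-catalysed SN2 opening with inversion, forms ring-B C4–C5) to give tert-butyl (4S)-4-[(2S)-1-{[tert-butyl(dimethyl)silyl]oxy}-2-hydroxypropan-2-yl]-6-(1,3-dioxolan-2-yl)hexanoate F1. Pyridinium tosylate in wet acetone would release the aldehyde, which closes on the tertiary alcohol to the lactol tert-butyl 3-[(2S,3S)-2-({[tert-butyl(dimethyl)silyl]oxy}methyl)-6-hydroxy-2-methyloxan-3-yl]propanoate F2. TEMPO with PhI(OAc)2 would oxidise it to the δ-lactone tert-butyl 3-[(2S,3R)-2-({[tert-butyl(dimethyl)silyl]oxy}methyl)-2-methyl-6-oxooxan-3-yl]propanoate F3. LiN(iPr)2 (THF, −78 → 0 °C) would then generate the tert-butyl ester enolate, which attacks the lactone carbonyl (Dieckmann-type C-acylation, forms C1–C2) and expels the tertiary alkoxide, giving 12 directly; steps 5 and 7 are then not needed.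

Step 13 (bromonium cyclisation). Capture of the cation by the enol oxygen (O-cyclisation), or simple bromination or HBr loss at the alkene, may compete with C–C bond formation. The fallback sets out from 19 and returns at 20. Compound 19 would be cyclised with Hg(OTf)2·PhNMe2 (MeNO2, −20 °C; then aqueous NaCl), a cation–olefin cyclisation that β-keto esters terminate at carbon, to give racemic methyl (1RS,3RS)-3-(chloromercurio)-2,2-dimethyl-6-oxocyclohexane-1-carboxylate F4. Br2 and LiBr in pyridine under O2 would then replace mercury by bromine (radical brominative demercuration; the equatorial bromide is expected as the major, separable epimer), returning to 20.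

Step 19 (olefination). Slow addition of the β-branched sulfonyl anion to the fully substituted, neopentyl-type aldehyde and erosion of the E selectivity may occur. The fallback sets out from 23 and 17 and returns at 26. Alcohol 23 would be oxidised with Dess–Martin periodinane to (1R,3S)-3-bromo-2,2-dimethyl-6-methylidenecyclohexane-1-carbaldehyde F5, condensed with hydrazine hydrate to its E-hydrazone F6, and iodinated with I2 and Et3N (Barton hydrazone iodination) to [(1R,3S)-3-bromo-2,2-dimethyl-6-methylidenecyclohexyl]diiodomethane F7. F7, 17 and CrCl2 in THF/DMF would then give 26 by Takai–Utimoto alkylidenation, an E-selective olefination that needs no strong base; unactivated secondary alkyl bromides are not expected to be reduced by CrCl2 at room temperature.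

Further compounds
F1 | step 6 | tert-butyl (4S)-4-[(2S)-1-{[tert-butyl(dimethyl)silyl]oxy}-2-hydroxypropan-2-yl]-6-(1,3-dioxolan-2-yl)hexanoate | CC(C)(C)[Si](C)(C)OC[C@@](C)(O)[C@H](CCC(=O)OC(C)(C)C)CCC1OCCO1
F2 | step 6 | tert-butyl 3-[(2S,3S)-2-({[tert-butyl(dimethyl)silyl]oxy}methyl)-6-hydroxy-2-methyloxan-3-yl]propanoate (anomers) | CC(C)(C)[Si](C)(C)OC[C@@]1(C)OC(O)CC[C@H]1CCC(=O)OC(C)(C)C
F3 | step 6 | tert-butyl 3-[(2S,3R)-2-({[tert-butyl(dimethyl)silyl]oxy}methyl)-2-methyl-6-oxooxan-3-yl]propanoate | CC(C)(C)[Si](C)(C)OC[C@@]1(C)OC(=O)CC[C@H]1CCC(=O)OC(C)(C)C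
F4 | step 13 | methyl (1RS,3RS)-3-(chloromercurio)-2,2-dimethyl-6-oxocyclohexane-1-carboxylate (racemate, both enantiomers shown) | O=C1CC[C@H]([Hg]Cl)C(C)(C)[C@@H]1C(=O)OC.O=C1CC[C@@H]([Hg]Cl)C(C)(C)[C@H]1C(=O)OC
F5 | step 19 | (1R,3S)-3-bromo-2,2-dimethyl-6-methylidenecyclohexane-1-carbaldehyde | C=C1CC[C@H](Br)C(C)(C)[C@@H]1C=O
F6 | step 19 | (E)-{[(1R,3S)-3-bromo-2,2-dimethyl-6-methylidenecyclohexyl]methylidene}hydrazine | C=C1CC[C@H](Br)C(C)(C)[C@@H]1/C=N/N
F7 | step 19 | [(1R,3S)-3-bromo-2,2-dimethyl-6-methylidenecyclohexyl]diiodomethane | C=C1CC[C@H](Br)C(C)(C)[C@@H]1C(I)I
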